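## Retrosynthetic overview

1. The imidazolidinone ring is closed last: a urea on the quaternary carbon C10 attacks the aminal carbon C6 (an N,O-acetal on the pyrrole nitrogen); the forced cis-fusion sets C6.
2. The urea nitrogen on C10 comes from a Curtius rearrangement (retention) of a C10 carboxylic acid.
3. The pyrazinone ring comes from acylating the pyrrole nitrogen with the second carboxyl group, then reducing that acyl-pyrrole C=O to the carbinolamine (C6).
4. The C10 stereocentre comes from esterase desymmetrisation of a prochiral N-aroyl pyrrolidine-2,2-dicarboxylate (a disubstituted malonate).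
5. Ring order: pyrrolidine (aminomalonate + 1,3-dibromopropane), purchased dibromopyrrole, pyrazinone, imidazolidinone.

Locants: C10 is the quaternary ring-fusion carbon (the former malonate carbon); C6 is the carbon between C10 and the pyrrole nitrogen.

Assumption: a pig-liver-esterase isoenzyme that hydrolyses the pro-S ester of 8 with useful ee is found by screening the commercial recombinant isoenzymes; this selectivity is not known for this substrate.

## Route

Step 1
Reactants: 1 dimethyl 2-aminomalonate hydrochloride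
Product: 2 dimethyl 2-[(tert-butoxycarbonyl)amino]malonate
Conditions: Boc2O (1.1 equiv), NaHCO3 (2.5 equiv), THF/H2O 1:1, 0 °C → rt
Reagents that add atoms: di-tert-butyl dicarbonate, CC(C)(C)OC(=O)OC(=O)OC(C)(C)C
Why: Carbamate formation (N-Boc protection) on the free-based amine, which acidifies the malonate C–H and later lets the nitrogen close the ring as its anion.

Step 2
Reactants: 2 dimethyl 2-[(tert-butoxycarbonyl)amino]malonate; 3 1,3-dibromopropane
Product: 4 1-tert-butyl 2,2-dimethyl pyrrolidine-1,2,2-tricarboxylate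
Conditions: NaH (2.2 equiv), 3 (1.2 equiv), DMF, 0 °C → rt, then 50 °C
Reagents that add atoms: none
Why: Double alkylation, SN2 C-alkylation of the malonate anion followed by 5-exo-tet N-alkylation of the carbamate anion, gives the achiral pyrrolidine diester.

Step 3
Reactants: 4 1-tert-butyl 2,2-dimethyl pyrrolidine-1,2,2-tricarboxylate
Product: 5 dimethyl pyrrolidine-2,2-dicarboxylate hydrochloride
Conditions: 4 M HCl in 1,4-dioxane, rt
Reagents that add atoms: hydrogen chloride, Cl
Why: Acidolytic Boc cleavage leaves the methyl esters intact and gives the amine as its storable hydrochloride.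

Step 4
Reactants: 6 4,5-dibromo-1H-pyrrole-2-carboxylic acid
Product: 7 4,5-dibromo-1H-pyrrole-2-carbonyl chloride
Conditions: (COCl)2 (1.5 equiv), DMF (cat.), CH2Cl2, 0 °C → rt; evaporate, use crude
Reagents that add atoms: oxalyl chloride, O=C(Cl)C(Cl)=O
Why: Vilsmeier-catalysed acid chloride formation, to which the electron-poor dibromopyrrole N–H is inert.

Step 5
Reactants: 5 dimethyl pyrrolidine-2,2-dicarboxylate hydrochloride; 7 4,5-dibromo-1H-pyrrole-2-carbonyl chloride
Product: 8 dimethyl 1-(4,5-dibromo-1H-pyrrole-2-carbonyl)pyrrolidine-2,2-dicarboxylate (prochiral)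
Conditions: pyridine (4 equiv), DMAP (0.2 equiv), CH2Cl2, 0 → 40 °C
Reagents that add atoms: none
Why: DMAP-catalysed nucleophilic acyl substitution, where an acid chloride is needed for this hindered, weakly nucleophilic amine and the weak base pyridine avoids ketene-type self-condensation of 7.

Step 6
Reactants: 8 dimethyl 1-(4,5-dibromo-1H-pyrrole-2-carbonyl)pyrrolidine-2,2-dicarboxylate
Product: 9 (2R)-1-(4,5-dibromo-1H-pyrrole-2-carbonyl)-2-(methoxycarbonyl)pyrrolidine-2-carboxylic acid
Conditions: pig liver esterase (a carboxylesterase, serine hydrolase, EC 3.1.1.1), 0.2 M K-phosphate pH 7.5/DMSO 9:1, 30 °C; then pH 3, EtOAc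
Reagents that add atoms: water, O
Why: Enzymatic desymmetrisation of a prochiral disubstituted malonate, in which the chiral active site of the carboxylesterase hydrolyses only the pro-S ester and stops at the half-ester, creating the quaternary stereocentre (R) by asymmetric biocatalysis.

Step 7
Reactants: 9 (2R)-1-(4,5-dibromo-1H-pyrrole-2-carbonyl)-2-(methoxycarbonyl)pyrrolidine-2-carboxylic acid
Product: 10 tricyclic acyl-pyrrole dione (the CO2H carbon of 9 is now C6 and acylates the pyrrole nitrogen, closing the six-membered ring pyrrole-N–C6(=O)–C10–N–C(=O)–pyrrole-C2; CO2Me on C10, R)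
Conditions: DCC (1.1 equiv), DMAP (0.1 equiv), CH2Cl2, 0 °C → rt; use crude, anhydrous
Reagents that add atoms: none
Why: Carbodiimide (Steglich-type) activation and intramolecular N-acylation of the acidic pyrrole N–H close the six-membered ring, and the quaternary centre cannot epimerise.

Step 8
Reactants: 10 tricyclic acyl-pyrrole dione
Product: 11 C6-carbinolamine (C6–OH on the pyrrole nitrogen, CO2Me on C10, R at C10, C6 epimers)
Conditions: NaBH4 (1.0 equiv), THF/H2O 10:1, −10 °C; AcOH quench
Reagents that add atoms: none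
Why: Chemoselective borohydride reduction of the ketone-like N-acylpyrrole carbonyl stops at the cyclic carbinolamine while the ester and tertiary amide are untouched, and the new C6 centre forms as an inconsequential epimer mixture.

Step 9
Reactants: 11 C6-carbinolamine
Product: 12 C6-methoxy N,O-acetal methyl ester (R at C10, C6 epimers)
Conditions: p-TsOH·H2O (0.1 equiv), MeOH, 3 Å MS, 40 °C
Reagents that add atoms: methanol, CO
Why: Acid-catalysed N,O-acetal formation masks C6 so that the base of step 10 cannot open the ring to an α-formyl ester and cause retro-Claisen loss.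

Step 10
Reactants: 12 C6-methoxy N,O-acetal methyl ester
Product: 13 C6-methoxy N,O-acetal C10-carboxylic acid (R at C10)
Conditions: LiOH·H2O (3 equiv), THF/H2O 3:1, rt → 45 °C; then 1 M HCl to pH 3, 0 °C
Reagents that add atoms: lithium hydroxide, [Li+].[OH-]
Why: Saponification of the only remaining ester, to which the N,O-acetal, the tertiary amide and the aryl bromides are stable.

Step 11
Reactants: 13 C6-methoxy N,O-acetal C10-carboxylic acid
Product: 16 C10-urea (NH–CO–NH2 on C10, OMe on C6), via acyl azide 14 (not isolated), via isocyanate 15 (not isolated)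
Conditions: DPPA (1.2 equiv), Et3N (1.3 equiv), toluene, rt then 80 °C; then NH3 (0.5 M in 1,4-dioxane), 0 °C → rt
Reagents that add atoms: diphenylphosphoryl azide, [N-]=[N+]=NP(=O)(Oc1ccccc1)Oc1ccccc1; ammonia, N
Why: Curtius rearrangement moves the tertiary C10 to nitrogen with retention of configuration, and ammonia captures the isocyanate as the primary urea.

Step 12
Reactants: 16 C10-urea
Product: 17 dibromophakellstatin (C6 S, C10 R)
Conditions: TFA (10 equiv), CH2Cl2, 4 Å MS, 0 °C → rt
Reagents that add atoms: none
Why: Acid-promoted intramolecular amidoalkylation (N,O-acetal to N,N-aminal exchange), in which the urea NH2 replaces methanol at C6 in a five-membered ring closure that can only be cis-fused, so C10 (R) dictates C6 (S) under thermodynamic control.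

## Compound list

1 | dimethyl 2-aminomalonate hydrochloride | COC(=O)C(N)C(=O)OC.Cl | starting material
2 | dimethyl 2-[(tert-butoxycarbonyl)amino]malonate | COC(=O)C(NC(=O)OC(C)(C)C)C(=O)OC | intermediate
3 | 1,3-dibromopropane | BrCCCBr | starting material
4 | 1-tert-butyl 2,2-dimethyl pyrrolidine-1,2,2-tricarboxylate | COC(=O)C1(C(=O)OC)CCCN1C(=O)OC(C)(C)C | intermediate
5 | dimethyl pyrrolidine-2,2-dicarboxylate hydrochloride | COC(=O)C1(C(=O)OC)CCCN1.Cl | intermediate
6 | 4,5-dibromo-1H-pyrrole-2-carboxylic acid | OC(=O)c1cc(Br)c(Br)[nH]1 | starting material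
7 | 4,5-dibromo-1H-pyrrole-2-carbonyl chloride | ClC(=O)c1cc(Br)c(Br)[nH]1 | intermediate
8 | dimethyl 1-(4,5-dibromo-1H-pyrrole-2-carbonyl)pyrrolidine-2,2-dicarboxylate | COC(=O)C1(C(=O)OC)CCCN1C(=O)c1cc(Br)c(Br)[nH]1 | intermediate
9 | (2R)-1-(4,5-dibromo-1H-pyrrole-2-carbonyl)-2-(methoxycarbonyl)pyrrolidine-2-carboxylic acid | COC(=O)[C@]1(C(=O)O)CCCN1C(=O)c1cc(Br)c(Br)[nH]1 | intermediate
10 | tricyclic acyl-pyrrole dione, CO2Me on C10 (R) | COC(=O)[C@]12CCCN1C(=O)c1cc(Br)c(Br)n1C2=O | intermediate
11 | C6-carbinolamine, CO2Me on C10 (R), C6 epimers | COC(=O)[C@]12CCCN1C(=O)c1cc(Br)c(Br)n1C2O | intermediate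
12 | C6-methoxy N,O-acetal methyl ester (R at C10), C6 epimers | COC(=O)[C@]12CCCN1C(=O)c1cc(Br)c(Br)n1C2OC | intermediate
13 | C6-methoxy N,O-acetal C10-carboxylic acid (R at C10), C6 epimers | OC(=O)[C@]12CCCN1C(=O)c1cc(Br)c(Br)n1C2OC | intermediate
14 | C10-acyl azide of 13 | [N-]=[N+]=NC(=O)[C@]12CCCN1C(=O)c1cc(Br)c(Br)n1C2OC | intermediate
15 | C10-isocyanate | O=C=N[C@]12CCCN1C(=O)c1cc(Br)c(Br)n1C2OC | intermediate
16 | C10-urea with C6–OMe, C6 epimers | NC(=O)N[C@]12CCCN1C(=O)c1cc(Br)c(Br)n1C2OC | intermediate
17 | dibromophakellstatin | O=C1N[C@H]2n3c(cc(Br)c3Br)C(=O)N3CCC[C@]23N1 | target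

## Step count and risks

Total steps: 12. Longest linear sequence: 11 (steps 1–3 and 5–12); step 4 is a one-step side branch.

**Step 6 (esterase desymmetrisation).** The enantioselectivity, or even acceptance of this bulky substrate, may be poor. The fallback sets out from 8 and returns at 13.
- Reduce both esters of 8 with LiBH4 (THF, 0 °C → rt) to the prochiral diol F1.
- Desymmetrise with a lipase (Burkholderia cepacia lipase, vinyl acetate, MTBE, 30 °C, selected by screening) to the monoacetate F2, whose free CH2OH is the future C6 arm. Use it at once to avoid acetyl migration.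
- Oxidise with Dess–Martin periodinane to the aldehyde F3, which is not isolated and closes onto the pyrrole N–H to the carbinolamine acetate F4.
- p-TsOH/MeOH gives the methyl N,O-acetal acetate F5, and K2CO3/MeOH frees the primary alcohol F6.
- Dess–Martin oxidation to the aldehyde F7, then Pinnick oxidation (NaClO2, NaH2PO4, 2-methyl-2-butene), gives acid 13.

**Step 8 (partial reduction of the acyl-pyrrole).** The carbinolamine may open and be reduced further. The fallback sets out from 10 and returns at 11. Reduce 10 fully with excess NaBH4 (THF/H2O, 0 °C → rt) to the ring-opened primary alcohol F8. Re-oxidise with Dess–Martin periodinane (NaHCO3, CH2Cl2) to the aldehyde F9, which is not isolated and closes onto the pyrrole N–H to give 11.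

**Step 12 (acid-mediated urea closure onto C6).** Ionisation at C6 may be sluggish, or the pyrrole C3 may compete if the pyrrole N–C6 bond opens. The fallback sets out from 16 and returns at 17. Treat 16 with PhSO2Na in HCO2H/H2O at rt; the acetal opens, the urea condenses with the aldehyde carbon, and sulfinate traps the resulting acyliminium as the spiro α-ureido sulfone F10 (pyrrole N–H free). Cs2CO3 in MeCN then eliminates sulfinate to the cyclic N-acylimine F11, which is not isolated, and the pyrrolide nitrogen adds to it in a six-membered ring closure that can only give N-attack and the cis-fused 17.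

## Further compounds

F1 | step 6 | [1-(4,5-dibromo-1H-pyrrole-2-carbonyl)pyrrolidine-2,2-diyl]dimethanol | OCC1(CO)CCCN1C(=O)c1cc(Br)c(Br)[nH]1
F2 | step 6 | monoacetate of F1 (free CH2OH is the future C6 arm) | CC(=O)OC[C@]1(CO)CCCN1C(=O)c1cc(Br)c(Br)[nH]1
F3 | step 6 | aldehyde from F2 (not isolated) | CC(=O)OC[C@]1(C=O)CCCN1C(=O)c1cc(Br)c(Br)[nH]1
F4 | step 6 | C6-carbinolamine with CH2OAc on C10 | CC(=O)OC[C@]12CCCN1C(=O)c1cc(Br)c(Br)n1C2O
F5 | step 6 | C6-methoxy N,O-acetal with CH2OAc on C10 | CC(=O)OC[C@]12CCCN1C(=O)c1cc(Br)c(Br)n1C2OC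
F6 | step 6 | C6-methoxy N,O-acetal with CH2OH on C10 | OC[C@]12CCCN1C(=O)c1cc(Br)c(Br)n1C2OC
F7 | step 6 | C6-methoxy N,O-acetal with CHO on C10 | O=C[C@]12CCCN1C(=O)c1cc(Br)c(Br)n1C2OC
F8 | step 8 | methyl 1-(4,5-dibromo-1H-pyrrole-2-carbonyl)-2-(hydroxymethyl)pyrrolidine-2-carboxylate | COC(=O)[C@]1(CO)CCCN1C(=O)c1cc(Br)c(Br)[nH]1
F9 | step 8 | methyl 1-(4,5-dibromo-1H-pyrrole-2-carbonyl)-2-formylpyrrolidine-2-carboxylate (not isolated) | COC(=O)[C@]1(C=O)CCCN1C(=O)c1cc(Br)c(Br)[nH]1
F10 | step 12 | spiro α-ureido sulfone (4-phenylsulfonyl-imidazolidin-2-one spiro-fused at C10 to the N-aroyl pyrrolidine) | O=C1N[C@@]2(CCCN2C(=O)c2cc(Br)c(Br)[nH]2)C(S(=O)(=O)c2ccccc2)N1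
F11 | step 12 | cyclic N-acylimine from F10 (not isolated) | O=C1N[C@@]2(CCCN2C(=O)c2cc(Br)c(Br)[nH]2)C=N1
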